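Cuts, in retrosynthetic order: the O9–acyl bond; C7–C11 (isopropenyl, by epoxide opening); C10–C14 and C5–C14 (a cyclopropane standing in for the C5 methyl); C4–C5 (Heck closure of ring A); C1–C10 (aryl anion plus epoxide); C3–C4 (vinyl Grignard plus epichlorohydrin).
Enabling feature: methyl C14 sits on quaternary C5 of the ring A/ring B fusion, next to C10–H and two bonds from the C9 oxygen of ring B, so a 9β-carbinol on a Δ5(10)-octalin can hand a CH2 to C5=C10 and the derived C9 ketone can then cut C10–C14.
Forward: ring B enters as 1,3-dimethoxybenzene, is alkylated at C10 with the C1–C4 chain and Birch-reduced to a 1,3-dione; ring A closes by a 6-exo Heck reaction of the dione monotriflate; the three-membered ring is made in step 12 and opened in step 14.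
Ring B is then dehydrogenated to the Δ7-enone, taken to the 9α-allylic alcohol, epoxidised, opened at C7 with an isopropenyl copper reagent, acylated at O9 and desilylated.
Stereochemistry: C2 from (S)-epichlorohydrin; C4 by hydroxyl-directed hydrogenation; a temporary C9 carbinol by CBS reduction, relayed to C5 by the directed cyclopropanation; C10 by enolate protonation to the trans-decalone; C9 by α-face hydride addition then Mitsunobu inversion; C8 and C7 by hydroxyl-directed epoxidation and trans-diaxial opening.

Key step: step 12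

Remark: the SMILES is read as a trans-fused eremophilane (ring A = C1–C5 and C10, ring B = C5–C10, C14 and C15 = methyls on C5 and C4, C11–C13 = isopropenyl on C7) with 2α-OH, 4β-Me, 5β-Me, 7β-isopropenyl, 8α-OH, 9α-acyloxy, 10α-H and a Z enoate; β is the face of the C5 methyl, and all bicyclic intermediates are named with this numbering.

Step 1
Reactants: 1 (S)-epichlorohydrin; 2 vinylmagnesium bromide
Product: 3 (S)-1-chloropent-4-en-2-ol
Conditions: CuI (10 mol%), THF, −78 → −20 °C; aq. NH4Cl
Reagents that add atoms: none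
Why: Copper-catalysed Grignard opening of the epoxide (SN2 at the unsubstituted CH2) is faster than attack at the C–Cl bond at low temperature and leaves the carbinol stereocentre untouched, so the (S) configuration is carried over.

Step 2
Reactants: 3 (S)-1-chloropent-4-en-2-ol
Product: 4 (S)-2-allyloxirane
Conditions: NaOH (powder), Et2O, rt; distil
Reagents that add atoms: none
Why: Intramolecular Williamson etherification (3-exo-tet closure of the alkoxide onto CH2Cl) re-forms an epoxide without breaking a bond at the stereocentre, which therefore stays (S).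

Step 3
Reactants: 5 1,3-dimethoxybenzene; 4 (S)-2-allyloxirane
Product: 7 (S)-1-(2,6-dimethoxyphenyl)pent-4-en-2-ol, via 2,6-dimethoxyphenyllithium 6 (not isolated)
Conditions: n-BuLi, THF, 0 °C → rt; then 4, BF3·OEt2, −78 °C; aq. NH4Cl
Reagents that add atoms: none
Why: Directed ortho-lithiation of 5 between its two methoxy groups gives aryllithium 6, whose BF3-assisted SN2 opening of epoxide 4 at the terminal carbon forms the C1–C10 bond and leaves C2 unchanged.

Step 4
Reactants: 7 (S)-1-(2,6-dimethoxyphenyl)pent-4-en-2-ol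
Product: 8 triisopropylsilyl (TIPS) ether of 7
Conditions: TIPSOTf, 2,6-lutidine, CH2Cl2, 0 °C
Reagents that add atoms: triisopropylsilyl trifluoromethanesulfonate, CC(C)[Si](OS(=O)(=O)C(F)(F)F)(C(C)C)C(C)C
Why: Silyl ether formation with a silyl triflate is routine for secondary alcohols, and the TIPS group is chosen because it withstands both lithium in ammonia and the aqueous acid of the next step.

Step 5
Reactants: 8 TIPS ether of 7
Product: 10 2-[(S)-2-(TIPS-oxy)pent-4-enyl]cyclohexane-1,3-dione, via bis(enol ether) 9 (not isolated)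
Conditions: Li, NH3(l), THF, t-BuOH, −78 → −33 °C; then 1 M HCl, THF, rt
Reagents that add atoms: water, O
Why: Birch reduction of a 2-alkyl-1,3-dimethoxybenzene places both methoxy groups on the double bonds of a 1,4-diene, and acid hydrolysis of the two enol ethers then gives the 2-alkylcyclohexane-1,3-dione, while the isolated terminal alkene and the TIPS ether are inert to both stages.

Step 6
Reactants: 10 2-[(S)-2-(TIPS-oxy)pent-4-enyl]cyclohexane-1,3-dione
Product: 11 3-oxo-2-[(S)-2-(TIPS-oxy)pent-4-enyl]cyclohex-1-enyl triflate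
Conditions: Tf2O, pyridine, CH2Cl2, −78 → 0 °C
Reagents that add atoms: trifluoromethanesulfonic anhydride, O=S(=O)(OS(=O)(=O)C(F)(F)F)C(F)(F)F
Why: O-Sulfonylation of the enol of a symmetrical cyclic 1,3-dione gives a single β-triflyloxy enone, which is a standard activated partner for palladium-catalysed C–C bond formation.

Step 7
Reactants: 11 3-oxo-2-[(S)-2-(TIPS-oxy)pent-4-enyl]cyclohex-1-enyl triflate
Product: 12 4-methylene-2α-(TIPS-oxy)-Δ5(10)-octalin-9-one
Conditions: Pd(OAc)2 (10 mol%), PPh3, Et3N, MeCN, 70 °C
Reagents that add atoms: none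
Why: Intramolecular Heck reaction in which zerovalent palladium (formed in the flask from Pd(OAc)2 and PPh3) inserts into the C5–OTf bond, the vinylpalladium adds 6-exo-trig to the terminal alkene to form C4–C5 and close ring A, and β-hydride elimination of the only available hydrogen (on C4) leaves the exocyclic C4=C15 methylene.

Step 8
Reactants: 12 4-methylene-2α-(TIPS-oxy)-Δ5(10)-octalin-9-one
Product: 13 2α-hydroxy-4-methylene-Δ5(10)-octalin-9-one
Conditions: TBAF, AcOH, THF, 0 °C → rt
Reagents that add atoms: none
Why: Fluoride cleavage of the silyl ether, buffered with acetic acid so that the dienone never meets a free alkoxide, releases the C2 hydroxyl needed as a directing group.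

Step 9
Reactants: 13 2α-hydroxy-4-methylene-Δ5(10)-octalin-9-one
Product: 14 2α-hydroxy-4β-methyl-Δ5(10)-octalin-9-one
Conditions: H2 (1 atm), [Ir(cod)(PCy3)(py)]PF6 (5 mol%), CH2Cl2, 0 °C
Reagents that add atoms: none
Why: Hydroxyl-directed homogeneous hydrogenation in which the cationic iridium catalyst is anchored by the 2α-hydroxyl (homoallylic to C4=C15) and adds H2 to the α face of the 1,1-disubstituted alkene, so that C4–H is cis to the hydroxyl and the new methyl stereocentre is 4β, while the tetrasubstituted, electron-poor C5=C10 alkene should not react.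

Step 10
Reactants: 14 2α-hydroxy-4β-methyl-Δ5(10)-octalin-9-one
Product: 15 2α-(TBS-oxy)-4β-methyl-Δ5(10)-octalin-9-one
Conditions: TBSCl, imidazole, DMF, rt
Reagents that add atoms: tert-butyldimethylsilyl chloride, CC(C)(C)[Si](C)(C)Cl
Why: Silylation with a silyl chloride and imidazole is too mild to epimerise the γ-stereocentre C4 and masks the C2 hydroxyl so that it cannot compete as a directing group in the cyclopropanation.

Step 11
Reactants: 15 2α-(TBS-oxy)-4β-methyl-Δ5(10)-octalin-9-one
Product: 16 2α-(TBS-oxy)-4β-methyl-Δ5(10)-octalin-9β-ol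
Conditions: (R)-2-methyl-CBS-oxazaborolidine (20 mol%), catecholborane, toluene, −78 °C
Reagents that add atoms: none
Why: Corey–Bakshi–Shibata reduction of an α-substituted cyclic enone is reagent-controlled, and with the fully substituted alkene carbon C10 as the large group and the C8 methylene as the small one the (R)-catalyst should deliver hydride to the α face of C9 to give the (9S), 9β-allylic alcohol, with catecholborane ensuring 1,2-selectivity.

Step 12
Reactants: 16 2α-(TBS-oxy)-4β-methyl-Δ5(10)-octalin-9β-ol; 17 diiodomethane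
Product: 19 5β,10β-methano-2α-(TBS-oxy)-4β-methyldecalin-9β-ol, via ethylzinc alkoxide 18 (not isolated)
Conditions: Et2Zn, 17, CH2Cl2, 0 °C → rt; aq. NH4Cl
Reagents that add atoms: none
Why: Et2Zn first converts the 9β-hydroxyl into ethylzinc alkoxide 18 and, with 17, forms an iodomethylzinc carbenoid that is held by the alkoxide oxygen and transfers CH2 to the C5=C10 alkene through a butterfly-type transition state, forming C5–C14 and C10–C14 in one concerted, stereospecific [2+1] event. The closest known reaction type is the hydroxyl-directed Simmons–Smith cyclopropanation of cyclic allylic alcohols with Et2Zn and CH2I2, which is established for tetrasubstituted ring-fusion alkenes. The three-membered ring is closed by this concerted syn addition of the methylene to one alkene face and not by a stepwise ring closure. Both new stereocentres, C5 and C10, are set together by the 9β-oxygen, because the carbenoid can only reach the face that carries the zinc alkoxide, so C14 ends β and cis to the C4 methyl. The selectivity needed is facial (β over α) on an alkene whose β face is flanked by the pseudoaxial C4 methyl, and it is secured by the allylic zinc alkoxide on the β face, by the bulky, non-coordinating silyl ether at C2 on the α face and by the absence of any other alkene in 16. The TBS ether and the carbinol should tolerate the weakly Lewis acidic zinc salts at 0 °C.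

Step 13
Reactants: 19 5β,10β-methano-2α-(TBS-oxy)-4β-methyldecalin-9β-ol
Product: 20 5β,10β-methano-2α-(TBS-oxy)-4β-methyldecalin-9-one
Conditions: DMP, NaHCO3, CH2Cl2, rt
Reagents that add atoms: none
Why: Dess–Martin oxidation converts the secondary cyclopropylcarbinol into the conjugated cyclopropyl ketone under buffered, non-acidic conditions that avoid cyclopropylcarbinyl cation rearrangement and touch no stereocentre.

Step 14
Reactants: 20 5β,10β-methano-2α-(TBS-oxy)-4β-methyldecalin-9-one
Product: 22 2α-(TBS-oxy)-4β,5β-dimethyl-trans-decalin-9-one (10α-H), via lithium enolate 21 (not isolated)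
Conditions: Li, NH3(l), THF, −78 °C; then NH4Cl
Reagents that add atoms: none
Why: Dissolving-metal reductive cleavage of a conjugated cyclopropyl ketone breaks the exocyclic C10–C14 bond, which overlaps with the carbonyl π system far better than the ring-fusion C5–C10 bond, so that C14 becomes the 5β-methyl group, and lithium enolate 21 is then protonated at C10 on the α face (axial, opposite the angular methyl) to give the trans-fused decalone, which is also the more stable C10 epimer.

Step 15
Reactants: 22 2α-(TBS-oxy)-4β,5β-dimethyl-trans-decalin-9-one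
Product: 24 2α-(TBS-oxy)-4β,5β-dimethyl-10αH-Δ7-octalin-9-one, via silyl enol ether 23 (not isolated)
Conditions: LiN(iPr)2, TMSCl, THF, −78 °C; then Pd(OAc)2, MeCN, rt
Reagents that add atoms: none
Why: Saegusa–Ito oxidation in which kinetic deprotonation with in situ silylation occurs at the C8 methylene and not at the hindered C10 methine, and Pd(OAc)2 converts silyl enol ether 23 into the Δ7-enone by β-hydride elimination from C7 without touching C10.

Step 16
Reactants: 24 2α-(TBS-oxy)-4β,5β-dimethyl-10αH-Δ7-octalin-9-one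
Product: 25 2α-(TBS-oxy)-4β,5β-dimethyl-10αH-Δ7-octalin-9β-ol
Conditions: i-Bu2AlH, CH2Cl2, −78 °C; aq. potassium sodium tartrate
Reagents that add atoms: none
Why: 1,2-Reduction of the enone with the bulky hydride i-Bu2AlH should occur from the α face, because the β face of C9 is screened by the axial C5 methyl in a 1,3-diaxial relationship, which gives the 9β (pseudoaxial) allylic alcohol.

Step 17
Reactants: 25 2α-(TBS-oxy)-4β,5β-dimethyl-10αH-Δ7-octalin-9β-ol
Product: 26 9α-(4-nitrobenzoyloxy)-2α-(TBS-oxy)-4β,5β-dimethyl-10αH-Δ7-octalin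
Conditions: 4-nitrobenzoic acid, PPh3, DIAD, toluene, 0 °C → rt
Reagents that add atoms: 4-nitrobenzoic acid, O=C(O)c1ccc(cc1)[N+](=O)[O-]
Why: Mitsunobu reaction in which the activated 9β-hydroxyl is displaced by 4-nitrobenzoate in an SN2 process from the open α face, inverting C9 to the 9α configuration required in the target.

Step 18
Reactants: 26 9α-(4-nitrobenzoyloxy)-2α-(TBS-oxy)-4β,5β-dimethyl-10αH-Δ7-octalin
Product: 27 2α-(TBS-oxy)-4β,5β-dimethyl-10αH-Δ7-octalin-9α-ol
Conditions: K2CO3, MeOH, rt
Reagents that add atoms: none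
Why: Base-catalysed transesterification (methanolysis) of the activated 4-nitrobenzoate releases the 9α-allylic alcohol without affecting the TBS ether or any stereocentre.

Step 19
Reactants: 27 2α-(TBS-oxy)-4β,5β-dimethyl-10αH-Δ7-octalin-9α-ol
Product: 28 7α,8α-epoxy-2α-(TBS-oxy)-4β,5β-dimethyl-trans-decalin-9α-ol
Conditions: mCPBA, NaHCO3, CH2Cl2, 0 °C
Reagents that add atoms: 3-chloroperoxybenzoic acid, OOC(=O)c1cccc(Cl)c1
Why: Hydroxyl-directed peracid epoxidation (Prilezhaev reaction) of a cyclic allylic alcohol, in which hydrogen bonding to the pseudoequatorial 9α-hydroxyl and the shielding of the β face by the axial C5 methyl both steer oxygen to the α face and so set C7 and C8 as the 7α,8α-epoxide.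

Step 20
Reactants: 28 7α,8α-epoxy-2α-(TBS-oxy)-4β,5β-dimethyl-trans-decalin-9α-ol
Product: 29 7β-isopropenyl-2α-(TBS-oxy)-4β,5β-dimethyl-trans-decalin-8α,9α-diol
Conditions: isopropenylmagnesium bromide, CuI (30 mol%), THF, −30 → 0 °C; aq. NH4Cl
Reagents that add atoms: isopropenylmagnesium bromide, CC(=C)[Mg]Br
Why: Copper-catalysed Grignard opening of an epoxide in a conformationally locked trans-decalin must take place at C7 from the β face to give the trans-diaxial product (SN2 inversion at C7), and C7 is also the carbon remote from the C9 alkoxide, so the isopropenyl group should end 7β and the hydroxyl 8α.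

Step 21
Reactants: 29 7β-isopropenyl-2α-(TBS-oxy)-4β,5β-dimethyl-trans-decalin-8α,9α-diol; 30 (Z)-3-methylpent-2-enoic acid
Product: 33 9α-O-[(Z)-3-methylpent-2-enoyl] ester of 29, via dibutylstannylene acetal 31 (not isolated), via acid chloride 32 (not isolated)
Conditions: 29, Bu2SnO, toluene, reflux (−H2O); separately 30, 1-chloro-N,N,2-trimethylprop-1-en-1-amine, CH2Cl2, 0 °C; then combine, toluene, 0 °C → rt
Reagents that add atoms: none
Why: Regioselective acylation through a dibutylstannylene acetal, in which tin acetal 31 of the cis-8α,9α-diol raises the nucleophilicity of the equatorial O9 over the axial O8, while the base-free reaction with acid chloride 32 (made from 30 under neutral conditions) avoids the ketene and dienolate pathways that could scramble the Z double bond.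

Step 22
Reactants: 33 9α-O-[(Z)-3-methylpent-2-enoyl] ester of 29
Product: 34 CNP0129603.1
Conditions: HF·pyridine, pyridine, THF, 0 °C → rt
Reagents that add atoms: none
Why: Fluoride-mediated desilylation with buffered HF·pyridine removes the TBS ether at C2 under weakly acidic conditions in which neither acyl migration between O9 and O8 nor isomerisation of the enoate or the isopropenyl group is expected.

Compound list
1 | (S)-epichlorohydrin | ClC[C@@H]1CO1 | starting material
2 | vinylmagnesium bromide | C=C[Mg]Br | starting material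
3 | (S)-1-chloropent-4-en-2-ol | ClC[C@@H](O)CC=C | intermediate
4 | (S)-2-allyloxirane | C=CC[C@H]1CO1 | intermediate
5 | 1,3-dimethoxybenzene | COc1cccc(OC)c1 | starting material
6 | 2,6-dimethoxyphenyllithium (not isolated) | [Li]c1c(OC)cccc1OC | intermediate
7 | (S)-1-(2,6-dimethoxyphenyl)pent-4-en-2-ol | C=CC[C@H](O)Cc1c(OC)cccc1OC | intermediate
8 | (S)-1-(2,6-dimethoxyphenyl)-2-(triisopropylsilyloxy)pent-4-ene | C=CC[C@H](O[Si](C(C)C)(C(C)C)C(C)C)Cc1c(OC)cccc1OC | intermediate
9 | 1,5-dimethoxy-6-[(S)-2-(triisopropylsilyloxy)pent-4-enyl]cyclohexa-1,4-diene (not isolated) | C=CC[C@H](O[Si](C(C)C)(C(C)C)C(C)C)CC1C(OC)=CCC=C1OC | intermediate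
10 | 2-[(S)-2-(triisopropylsilyloxy)pent-4-enyl]cyclohexane-1,3-dione | C=CC[C@H](O[Si](C(C)C)(C(C)C)C(C)C)CC1C(=O)CCCC1=O | intermediate
11 | 3-oxo-2-[(S)-2-(triisopropylsilyloxy)pent-4-enyl]cyclohex-1-enyl trifluoromethanesulfonate | C=CC[C@H](O[Si](C(C)C)(C(C)C)C(C)C)CC1=C(OS(=O)(=O)C(F)(F)F)CCCC1=O | intermediate
12 | 4-methylene-2α-(triisopropylsilyloxy)-Δ5(10)-octalin-9-one | O=C1CCCC2=C1C[C@@H](O[Si](C(C)C)(C(C)C)C(C)C)CC2=C | intermediate
13 | 2α-hydroxy-4-methylene-Δ5(10)-octalin-9-one | O=C1CCCC2=C1C[C@@H](O)CC2=C | intermediate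
14 | 2α-hydroxy-4β-methyl-Δ5(10)-octalin-9-one | O=C1CCCC2=C1C[C@@H](O)C[C@@H]2C | intermediate
15 | 2α-(tert-butyldimethylsilyloxy)-4β-methyl-Δ5(10)-octalin-9-one | O=C1CCCC2=C1C[C@@H](O[Si](C)(C)C(C)(C)C)C[C@@H]2C | intermediate
16 | 2α-(tert-butyldimethylsilyloxy)-4β-methyl-Δ5(10)-octalin-9β-ol (9S) | O[C@H]1CCCC2=C1C[C@@H](O[Si](C)(C)C(C)(C)C)C[C@@H]2C | intermediate
17 | diiodomethane | ICI | starting material
18 | ethylzinc 9β-alkoxide of 16 (not isolated) | CC[Zn]O[C@H]1CCCC2=C1C[C@@H](O[Si](C)(C)C(C)(C)C)C[C@@H]2C | intermediate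
19 | 5β,10β-methano-2α-(tert-butyldimethylsilyloxy)-4β-methyldecalin-9β-ol (cyclopropane C5–C14–C10 on the β face) | O[C@H]1CCC[C@@]23C[C@@]12C[C@@H](O[Si](C)(C)C(C)(C)C)C[C@@H]3C | intermediate
20 | 5β,10β-methano-2α-(tert-butyldimethylsilyloxy)-4β-methyldecalin-9-one | O=C1CCC[C@@]23C[C@@]12C[C@@H](O[Si](C)(C)C(C)(C)C)C[C@@H]3C | intermediate
21 | lithium Δ9(10)-enolate of 22 (not isolated) | [Li]OC1=C2C[C@@H](O[Si](C)(C)C(C)(C)C)C[C@H](C)[C@@]2(C)CCC1 | intermediate
22 | 2α-(tert-butyldimethylsilyloxy)-4β,5β-dimethyl-trans-decalin-9-one (10α-H) | O=C1CCC[C@]2(C)[C@@H](C)C[C@H](O[Si](C)(C)C(C)(C)C)C[C@@H]12 | intermediate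
23 | 9-(trimethylsilyloxy)-Δ8-enol ether of 22 (not isolated) | C[Si](C)(C)OC1=CCC[C@]2(C)[C@@H](C)C[C@H](O[Si](C)(C)C(C)(C)C)C[C@@H]12 | intermediate
24 | 2α-(tert-butyldimethylsilyloxy)-4β,5β-dimethyl-10αH-Δ7-octalin-9-one | O=C1C=CC[C@]2(C)[C@@H](C)C[C@H](O[Si](C)(C)C(C)(C)C)C[C@@H]12 | intermediate
25 | 2α-(tert-butyldimethylsilyloxy)-4β,5β-dimethyl-10αH-Δ7-octalin-9β-ol | O[C@H]1C=CC[C@]2(C)[C@@H](C)C[C@H](O[Si](C)(C)C(C)(C)C)C[C@@H]12 | intermediate
26 | 9α-(4-nitrobenzoyloxy)-2α-(tert-butyldimethylsilyloxy)-4β,5β-dimethyl-10αH-Δ7-octalin | O=C(O[C@@H]1C=CC[C@]2(C)[C@@H](C)C[C@H](O[Si](C)(C)C(C)(C)C)C[C@@H]12)c1ccc(cc1)[N+](=O)[O-] | intermediate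
27 | 2α-(tert-butyldimethylsilyloxy)-4β,5β-dimethyl-10αH-Δ7-octalin-9α-ol | O[C@@H]1C=CC[C@]2(C)[C@@H](C)C[C@H](O[Si](C)(C)C(C)(C)C)C[C@@H]12 | intermediate
28 | 7α,8α-epoxy-2α-(tert-butyldimethylsilyloxy)-4β,5β-dimethyl-trans-decalin-9α-ol | O[C@@H]1[C@@H]3O[C@@H]3C[C@]2(C)[C@@H](C)C[C@H](O[Si](C)(C)C(C)(C)C)C[C@@H]12 | intermediate
29 | 7β-isopropenyl-2α-(tert-butyldimethylsilyloxy)-4β,5β-dimethyl-trans-decalin-8α,9α-diol | C=C(C)[C@H]1C[C@]2(C)[C@@H](C)C[C@H](O[Si](C)(C)C(C)(C)C)C[C@H]2[C@H](O)[C@@H]1O | intermediate
30 | (Z)-3-methylpent-2-enoic acid | CC/C(C)=C\C(=O)O | starting material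
31 | 8α,9α-O-dibutylstannylene acetal of 29 (not isolated) | C=C(C)[C@H]1C[C@]2(C)[C@@H](C)C[C@H](O[Si](C)(C)C(C)(C)C)C[C@H]2[C@@H]3O[Sn](CCCC)(CCCC)O[C@H]13 | intermediate
32 | (Z)-3-methylpent-2-enoyl chloride (not isolated) | CC/C(C)=C\C(Cl)=O | intermediate
33 | 9α-O-[(Z)-3-methylpent-2-enoyl]-7β-isopropenyl-2α-(tert-butyldimethylsilyloxy)-4β,5β-dimethyl-trans-decalin-8α-ol | C=C(C)[C@H]1C[C@]2(C)[C@@H](C)C[C@H](O[Si](C)(C)C(C)(C)C)C[C@H]2[C@H](OC(=O)/C=C(/C)CC)[C@@H]1O | intermediate
34 | CNP0129603.1, 2α,8α-dihydroxy-9α-[(Z)-3-methylpent-2-enoyloxy]-10αH-eremophil-11-ene | C=C(C)[C@H]1C[C@]2(C)[C@@H](C)C[C@H](O)C[C@H]2[C@H](OC(=O)/C=C(/C)CC)[C@@H]1O | target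

Total step count: 22. Longest linear sequence: 22 steps (1 → 34); 5, 17 and 30 enter at steps 3, 12 and 21.

Steps most likely to fail

Step 20. The sp2 carbon nucleophile has to reach C7 on the β face past the axial C5 methyl, so the opening may stall, magnesium halide may open the epoxide to a halohydrin, or base may eliminate it to an allylic alcohol. Fallback, setting out from 28: the slim, linear alkynylalane Et2AlC≡CSiMe3 (from trimethylsilylacetylene, n-BuLi and Et2AlCl; toluene, 0 °C → rt) should open the epoxide trans-diaxially at C7 to give 7β-(trimethylsilylethynyl)-2α-(TBS-oxy)-4β,5β-dimethyl-trans-decalin-8α,9α-diol F1. K2CO3 in MeOH then removes the alkyne silyl group to give the 7β-ethynyl diol F2. Negishi carboalumination (Me3Al, Cp2ZrCl2 cat., CH2Cl2; then H2O) places methyl on the internal alkyne carbon and, after protonolysis of the alkenylalane, gives the isopropenyl group. The route is rejoined at 29.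

Step 12. The β face of the tetrasubstituted C5=C10 alkene is flanked by the pseudoaxial 4β-methyl, so methylene transfer may be slow or lose facial selectivity. Fallback, setting out from 13: C4 is kept trigonal until after the cyclopropanation. Silylation (TBSCl, imidazole, DMF) gives 4-methylene-2α-(TBS-oxy)-Δ5(10)-octalin-9-one F3. The CBS system of step 11 reduces it to 4-methylene-2α-(TBS-oxy)-Δ5(10)-octalin-9β-ol F4. Et2Zn and 17 then cyclopropanate the hydroxyl-bearing C5=C10 alkene, now unencumbered, in preference to the remote exocyclic one, to give 5β,10β-methano-4-methylene-2α-(TBS-oxy)-decalin-9β-ol F5. Hydrogenation with H2 and RhCl(PPh3)3 in benzene should add hydrogen to the exocyclic methylene from the α face, away from the cyclopropane CH2, setting the 4β-methyl group. The route is rejoined at 19.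

Step 17. The pseudoaxial 9β-oxyphosphonium group has an anti-periplanar C10–H, so elimination to the C7=C8–C9=C10 diene or SN2′ attack at C7 may compete with clean inversion. Fallback, setting out from 24: Meerwein–Ponndorf–Verley reduction (Al(OiPr)3, i-PrOH, toluene, reflux) transfers hydride reversibly, so the carbinol epimers can equilibrate toward the pseudoequatorial 9α-alcohol, which avoids the 1,3-diaxial contact with the C5 methyl. This detour makes no new compound (F0). The route is rejoined at 27.

Further compounds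
F1 | step 20 | 7β-(trimethylsilylethynyl)-2α-(tert-butyldimethylsilyloxy)-4β,5β-dimethyl-trans-decalin-8α,9α-diol | C[Si](C)(C)C#C[C@H]1C[C@]2(C)[C@@H](C)C[C@H](O[Si](C)(C)C(C)(C)C)C[C@H]2[C@H](O)[C@@H]1O
F2 | step 20 | 7β-ethynyl-2α-(tert-butyldimethylsilyloxy)-4β,5β-dimethyl-trans-decalin-8α,9α-diol | C#C[C@H]1C[C@]2(C)[C@@H](C)C[C@H](O[Si](C)(C)C(C)(C)C)C[C@H]2[C@H](O)[C@@H]1O
F3 | step 12 | 4-methylene-2α-(tert-butyldimethylsilyloxy)-Δ5(10)-octalin-9-one | O=C1CCCC2=C1C[C@@H](O[Si](C)(C)C(C)(C)C)CC2=C
F4 | step 12 | 4-methylene-2α-(tert-butyldimethylsilyloxy)-Δ5(10)-octalin-9β-ol | O[C@H]1CCCC2=C1C[C@@H](O[Si](C)(C)C(C)(C)C)CC2=C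
F5 | step 12 | 5β,10β-methano-4-methylene-2α-(tert-butyldimethylsilyloxy)decalin-9β-ol | O[C@H]1CCC[C@@]23C[C@@]12C[C@@H](O[Si](C)(C)C(C)(C)C)CC3=C
F0 | step 17 | none | none
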